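**Retrosynthetic overview**

1. Target ⇐ its penta-O-isopropyl ether (global Lewis-acid dealkylation as the last step).
2. Both C2–aryl bonds and all four stereocentres ⇐ twofold enantioselective 1,4-arylation of an unsymmetrical 3,3'-bichromone with 4-isopropoxyphenylboronic acid, then trans-equilibration at C3/C3''.
3. C3–C3'' bond and the pyranone ring of the 7-oxygenated half ⇐ oxidative 1,2-shift of a chromon-3-yl group from Cβ to Cα of a chalcone-type enone, then acetal ring closure.
4. Enone ⇐ aldol condensation of a resorcinol-derived o-hydroxyacetophenone with a 5,7-dioxygenated 3-formylchromone (Vilsmeier–Haack; its 1,3,5-oxygen pattern comes from C–H borylation/oxidation of a resorcinol diether).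
5. Ring order: pyranone of the 5,7-dioxygenated half, then pyranone of the 7-oxygenated half, then both rings saturated together with the stereocentres set at the end.

Assumption: the three aryl isopropyl ethers used as starting materials are catalogue compounds and are bought; isopropyl is the only protecting group.

Stereochemistry check of the target: both halves are (2S,3R) with 2,3-trans substituents.

**Route**

Step 1
Reactants: 1 3-isopropoxyphenol
Product: 2 1-(2-hydroxy-4-isopropoxyphenyl)ethanone
Conditions: AcOH (1.5 equiv), BF3·OEt2 (3 equiv), 85 °C; then H2O–MeOH, 60 °C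
Reagents that add atoms: acetic acid, CC(=O)O
Why: Friedel–Crafts acylation (through the O-acetate and a Fries-type shift) goes para to the ether and ortho to OH because the chelated o-hydroxy ketone is the stable product, the minor 4-hydroxy-2-isopropoxy isomer being removed by chromatography; no stereocentre.

Step 2
Reactants: 3 1,3-diisopropoxybenzene
Product: 5 3,5-diisopropoxyphenol, via pinacol boronate 4 (not isolated)
Conditions: HBpin (1.5 equiv), [Ir(OMe)(cod)]2 (1.5 mol %), 4,4'-di-tert-butyl-2,2'-bipyridine (3 mol %), THF, 80 °C; then KHSO5 (as 2KHSO5·KHSO4·K2SO4), acetone–H2O, rt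
Reagents that add atoms: pinacolborane, [H]B1OC(C)(C)C(C)(C)O1 (boryl group, held in 4 only); potassium peroxymonosulfate KHSO5, [K+].[O-]S(=O)(=O)OO (the phenol oxygen of 5)
Why: The C–H borylation with [Ir(OMe)(cod)]2 is sterically controlled and takes the only C–H without an ortho substituent (C5), and oxidation of the C–B bond in the same flask gives the phenol with the 1,3,5-oxygen pattern (one-pot arene borylation/oxidation); no stereocentre.

Step 3
Reactants: 5 3,5-diisopropoxyphenol
Product: 6 1-(2-hydroxy-4,6-diisopropoxyphenyl)ethanone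
Conditions: AcOH (1.5 equiv), BF3·OEt2 (3 equiv), 60 °C; then H2O–MeOH, 60 °C
Reagents that add atoms: acetic acid, CC(=O)O
Why: Friedel–Crafts acylation of the electron-rich phenol at either of the two equivalent positions ortho to OH gives the chelated ketone, the site between the two isopropoxy groups being more hindered; no stereocentre.

Step 4
Reactants: 6 1-(2-hydroxy-4,6-diisopropoxyphenyl)ethanone
Product: 7 5,7-diisopropoxy-4-oxo-4H-chromene-3-carbaldehyde
Conditions: POCl3 (4 equiv), DMF, 0 °C → 50 °C; then ice–water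
Reagents that add atoms: N,N-dimethylformamide, CN(C)C=O (C2 and the formyl carbon); water, O (the formyl oxygen)
Why: Vilsmeier–Haack reaction: twofold formylation of the methyl ketone, ring closure by the ortho-hydroxyl with loss of dimethylamine and hydrolysis of the remaining iminium give the first pyranone ring with its 3-formyl group, the standard route to 3-formylchromones; no stereocentre.

Step 5
Reactants: 2 1-(2-hydroxy-4-isopropoxyphenyl)ethanone; 7 5,7-diisopropoxy-4-oxo-4H-chromene-3-carbaldehyde
Product: 8 (E)-3-[3-(2-hydroxy-4-isopropoxyphenyl)-3-oxoprop-1-en-1-yl]-5,7-diisopropoxy-4H-chromen-4-one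
Conditions: BF3·OEt2 (2.5 equiv), 1,4-dioxane, rt → 45 °C; then H2O–MeOH
Reagents that add atoms: none
Why: Lewis-acid-mediated Claisen–Schmidt (aldol) condensation of the boron-activated methyl ketone with the aldehyde, chosen because base would open the pyranone at C2 and because boron keeps the phenol from adding to the new enone; dehydration gives the conjugated E-alkene as the stable isomer.

Step 6
Reactants: 8 (E)-3-[3-(2-hydroxy-4-isopropoxyphenyl)-3-oxoprop-1-en-1-yl]-5,7-diisopropoxy-4H-chromen-4-one
Product: 10 5,7-diisopropoxy-3-(7-isopropoxy-4-oxo-4H-chromen-3-yl)-4H-chromen-4-one, via dimethyl acetal 9 (not isolated)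
Conditions: Tl(NO3)3·3H2O (1.2 equiv), MeOH–HC(OMe)3 (3:1), rt; filter off TlNO3; then 10% aq. HCl, 60 °C
Reagents that add atoms: methanol, CO (the two methoxy groups of 9 only)
Why: Proposed new method: methoxythallation of the enone puts trivalent thallium on Cα and OMe on Cβ, after which C3 of the chromone (the nucleophilic α-carbon of a β-alkoxy enone, whose ring oxygen takes up the positive charge at C2 in the bridged intermediate) shifts from Cβ to Cα as thallium leaves in its monovalent state, which forms the C3–C3'' bond, and the resulting β-keto acetal closes on the phenol in acid to the second pyranone ring; the closest known reaction is the Tl(NO3)3 oxidative 1,2-aryl shift of 2'-hydroxychalcones to isoflavones, which has not been shown with a chromon-3-yl migrating group.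

Step 7
Reactants: 11 1-bromo-4-isopropoxybenzene
Product: 14 (4-isopropoxyphenyl)boronic acid, via aryllithium 12 (not isolated), via lithium triisopropoxyborate 13 (not isolated)
Conditions: n-BuLi (1.05 equiv), THF, −78 °C; B(OiPr)3 (1.3 equiv), −78 °C → rt; then 1 M aq. HCl
Reagents that add atoms: n-butyllithium, [Li]CCCC (lithium of 12 and 13 only); triisopropyl borate, CC(C)OB(OC(C)C)OC(C)C (boron); water, O (the two hydroxyl oxygens of 14)
Why: Bromine–lithium exchange, trapping of the aryllithium with the borate ester and acidic hydrolysis, the standard arylboronic acid synthesis; no stereocentre.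

Step 8
Reactants: 10 5,7-diisopropoxy-3-(7-isopropoxy-4-oxo-4H-chromen-3-yl)-4H-chromen-4-one; 14 (4-isopropoxyphenyl)boronic acid
Product: 16 (2S,3R)-3-[(2S,3R)-5,7-diisopropoxy-2-(4-isopropoxyphenyl)-4-oxochroman-3-yl]-7-isopropoxy-2-(4-isopropoxyphenyl)chroman-4-one, via C3 epimer mixture 15 (not isolated)
Conditions: 14 (6 equiv), [Rh(OH)(cod)]2 (5 mol %), (S)-(6,6'-dimethoxybiphenyl-2,2'-diyl)bis[bis(3,4,5-trifluorophenyl)phosphine] (11 mol %), toluene–H2O (10:1), 50 °C; then 0.5 M HCl in MeOH–CH2Cl2, 40 °C
Reagents that add atoms: none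
Why: Proposed new method: an aryl–rhodium species (monovalent rhodium, formed by transmetallation) adds across each C2=C3 bond with aryl delivery to the Re face of C2 and of C2'' under control of the electron-poor (S)-diphosphine, which sets both benzylic centres as S independently (the mixed adduct is a separable diastereomer, so the ee of the main one is upgraded), protonation of the rhodium enolates gives 15, and acid enolisation then settles C3 and C3'' in the more stable 2,3-trans diequatorial arrangement, that is 3R and 3''R; the closest known reaction is the asymmetric Hayashi–Miyaura 1,4-addition of arylboronic acids to chromones unsubstituted at C3, which has not been shown on 3-substituted chromones or on a bichromone.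

Step 9
Reactants: 16 (2S,3R)-3-[(2S,3R)-5,7-diisopropoxy-2-(4-isopropoxyphenyl)-4-oxochroman-3-yl]-7-isopropoxy-2-(4-isopropoxyphenyl)chroman-4-one
Product: 17 (2S,3R)-3-[(2S,3R)-5,7-dihydroxy-2-(4-hydroxyphenyl)-4-oxochroman-3-yl]-7-hydroxy-2-(4-hydroxyphenyl)chroman-4-one
Conditions: BCl3 (10 equiv, 1 M in CH2Cl2), CH2Cl2, −78 °C → 0 °C; then H2O, 0 °C
Reagents that add atoms: none
Why: BCl3 dealkylation of aryl isopropyl ethers (the secondary alkyl leaves as 2-chloropropane, fastest at the chelated 5''-oxygen) frees all five phenols, and at 0 °C or below with the ketones and phenolates bound to boron neither retro-oxa-Michael opening at C2 nor enolisation at C3 is expected, so the four stereocentres are carried over unchanged.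

**Compound list**

1 | 3-isopropoxyphenol | CC(C)Oc1cccc(O)c1 | starting material
2 | 1-(2-hydroxy-4-isopropoxyphenyl)ethanone | CC(=O)c1ccc(OC(C)C)cc1O | intermediate
3 | 1,3-diisopropoxybenzene | CC(C)Oc1cccc(OC(C)C)c1 | starting material
4 | 2-(3,5-diisopropoxyphenyl)-4,4,5,5-tetramethyl-1,3,2-dioxaborolane | CC(C)Oc1cc(OC(C)C)cc(c1)B1OC(C)(C)C(C)(C)O1 | intermediate (not isolated)
5 | 3,5-diisopropoxyphenol | CC(C)Oc1cc(O)cc(OC(C)C)c1 | intermediate
6 | 1-(2-hydroxy-4,6-diisopropoxyphenyl)ethanone | CC(=O)c1c(O)cc(OC(C)C)cc1OC(C)C | intermediate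
7 | 5,7-diisopropoxy-4-oxo-4H-chromene-3-carbaldehyde | O=Cc1coc2cc(OC(C)C)cc(OC(C)C)c2c1=O | intermediate
8 | (E)-3-[3-(2-hydroxy-4-isopropoxyphenyl)-3-oxoprop-1-en-1-yl]-5,7-diisopropoxy-4H-chromen-4-one | CC(C)Oc1ccc(C(=O)/C=C/c2coc3cc(OC(C)C)cc(OC(C)C)c3c2=O)c(O)c1 | intermediate
9 | 3-[3-(2-hydroxy-4-isopropoxyphenyl)-1,1-dimethoxy-3-oxopropan-2-yl]-5,7-diisopropoxy-4H-chromen-4-one (racemic) | COC(OC)C(C(=O)c1ccc(OC(C)C)cc1O)c1coc2cc(OC(C)C)cc(OC(C)C)c2c1=O | intermediate (not isolated)
10 | 5,7-diisopropoxy-3-(7-isopropoxy-4-oxo-4H-chromen-3-yl)-4H-chromen-4-one | O=c1c(-c2coc3cc(OC(C)C)cc(OC(C)C)c3c2=O)coc2cc(OC(C)C)ccc12 | intermediate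
11 | 1-bromo-4-isopropoxybenzene | CC(C)Oc1ccc(Br)cc1 | starting material
12 | (4-isopropoxyphenyl)lithium | [Li]c1ccc(OC(C)C)cc1 | intermediate (not isolated)
13 | lithium (4-isopropoxyphenyl)triisopropoxyborate | [Li+].CC(C)O[B-](OC(C)C)(OC(C)C)c1ccc(OC(C)C)cc1 | intermediate (not isolated)
14 | (4-isopropoxyphenyl)boronic acid | CC(C)Oc1ccc(B(O)O)cc1 | intermediate
15 | (2S,2''S)-bis-adduct of 10, mixture of epimers at C3 and C3'' | O=C1c2ccc(OC(C)C)cc2O[C@H](c2ccc(OC(C)C)cc2)C1C1C(=O)c2c(OC(C)C)cc(OC(C)C)cc2O[C@@H]1c1ccc(OC(C)C)cc1 | intermediate (not isolated)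
16 | (2S,3R)-3-[(2S,3R)-5,7-diisopropoxy-2-(4-isopropoxyphenyl)-4-oxochroman-3-yl]-7-isopropoxy-2-(4-isopropoxyphenyl)chroman-4-one | O=C1c2ccc(OC(C)C)cc2O[C@H](c2ccc(OC(C)C)cc2)[C@H]1[C@H]1C(=O)c2c(OC(C)C)cc(OC(C)C)cc2O[C@@H]1c1ccc(OC(C)C)cc1 | intermediate
17 | (2S,3R)-3-[(2S,3R)-5,7-dihydroxy-2-(4-hydroxyphenyl)-4-oxochroman-3-yl]-7-hydroxy-2-(4-hydroxyphenyl)chroman-4-one | O=C1c2ccc(O)cc2O[C@H](c2ccc(O)cc2)[C@H]1[C@H]1C(=O)c2c(O)cc(O)cc2O[C@@H]1c1ccc(O)cc1 | target

**Count**

Total steps: 9. Longest linear sequence: 7 steps (steps 2, 3, 4, 5, 6, 8, 9, from 1,3-diisopropoxybenzene).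

**Three steps most likely to fail**

Step 6 (proposed new 1,2-shift). The chromon-3-yl group may migrate too slowly. The known side paths are attack of the free phenol on the thallated carbon (aurone-type products) and migration of the hydroxyaryl ring from the carbonyl carbon (ester products). A first remedy within the route is to acetylate the phenol of 8 beforehand. The fallback uses only known chemistry and leaves the shift out. It sets out from 1 and 5 and comes back at 10. Phenol 1 is acylated with bought succinic anhydride (BF3·OEt2, 90 °C) to 4-(2-hydroxy-4-isopropoxyphenyl)-4-oxobutanoic acid F1. This acid acylates phenol 5 under the conditions of step 3 to 1-(2-hydroxy-4-isopropoxyphenyl)-4-(2-hydroxy-4,6-diisopropoxyphenyl)butane-1,4-dione F2. Heating F2 with Me2NCH(OMe)2 in toluene gives the bis-enaminone 2,3-bis[(dimethylamino)methylidene]-1-(2-hydroxy-4-isopropoxyphenyl)-4-(2-hydroxy-4,6-diisopropoxyphenyl)butane-1,4-dione F3. In aq. HCl–MeOH both phenols close onto the enaminones with loss of dimethylamine (the standard enaminone route to chromones and isoflavones) to give 10.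

Step 8 (proposed new twofold arylation). Insertion into a 3-substituted, electron-rich chromone may be slow, above all for the second addition next to the new sp3 centre, and protodeboronation of 14 competes. If the sense of induction on 10 is opposite to that on simple chromones, the (R)-ligand is used. The fallback is racemic addition followed by resolution. It sets out from 10 and 11 and comes back at 16. Bromide 11 and Mg in THF give (4-isopropoxyphenyl)magnesium bromide F4. F4 (4 equiv) is added to 10 with CuI (20 mol %) in THF at −40 °C → 0 °C (known copper-catalysed aryl Grignard 1,4-addition to chromones and isoflavones), with NH4Cl quench and the same HCl equilibration. This gives the all-2,3-trans stereoisomer mixture of 3-[5,7-diisopropoxy-2-(4-isopropoxyphenyl)-4-oxochroman-3-yl]-7-isopropoxy-2-(4-isopropoxyphenyl)chroman-4-one F5. The two diastereomeric racemates of F5 are separated on silica, and the (2S*,3R*,2''S*,3''R*) racemate is resolved by preparative chromatography on a chiral stationary phase to give 16.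

Step 5 (aldol condensation with a 3-formylchromone). The aldehyde is prone to attack at C2 and the electron-rich partners may condense sluggishly. The fallback replaces the aldol by a Wittig olefination. It sets out from 2 and 7 and comes back at 8. Ketone 2 is brominated with CuBr2 (2 equiv, EtOAc–CHCl3, reflux) to 2-bromo-1-(2-hydroxy-4-isopropoxyphenyl)ethanone F6. PPh3 in toluene gives [2-(2-hydroxy-4-isopropoxyphenyl)-2-oxoethyl]triphenylphosphonium bromide F7. Aq. Na2CO3 gives the stabilised ylide 1-(2-hydroxy-4-isopropoxyphenyl)-2-(triphenyl-λ5-phosphanylidene)ethanone F8. F8 and aldehyde 7 in toluene at 90 °C give the E-enone 8 under neutral conditions.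

**Further compounds**

F1 | step 6 | 4-(2-hydroxy-4-isopropoxyphenyl)-4-oxobutanoic acid | OC(=O)CCC(=O)c1ccc(OC(C)C)cc1O
F2 | step 6 | 1-(2-hydroxy-4-isopropoxyphenyl)-4-(2-hydroxy-4,6-diisopropoxyphenyl)butane-1,4-dione | CC(C)Oc1ccc(C(=O)CCC(=O)c2c(O)cc(OC(C)C)cc2OC(C)C)c(O)c1
F3 | step 6 | 2,3-bis[(dimethylamino)methylidene]-1-(2-hydroxy-4-isopropoxyphenyl)-4-(2-hydroxy-4,6-diisopropoxyphenyl)butane-1,4-dione | CN(C)C=C(C(=O)c1ccc(OC(C)C)cc1O)C(=CN(C)C)C(=O)c1c(O)cc(OC(C)C)cc1OC(C)C
F4 | step 8 | (4-isopropoxyphenyl)magnesium bromide | CC(C)Oc1ccc([Mg]Br)cc1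
F5 | step 8 | 3-[5,7-diisopropoxy-2-(4-isopropoxyphenyl)-4-oxochroman-3-yl]-7-isopropoxy-2-(4-isopropoxyphenyl)chroman-4-one, all-2,3-trans stereoisomer mixture | O=C1c2ccc(OC(C)C)cc2OC(c2ccc(OC(C)C)cc2)C1C1C(=O)c2c(OC(C)C)cc(OC(C)C)cc2OC1c1ccc(OC(C)C)cc1
F6 | step 5 | 2-bromo-1-(2-hydroxy-4-isopropoxyphenyl)ethanone | O=C(CBr)c1ccc(OC(C)C)cc1O
F7 | step 5 | [2-(2-hydroxy-4-isopropoxyphenyl)-2-oxoethyl]triphenylphosphonium bromide | [Br-].O=C(C[P+](c1ccccc1)(c1ccccc1)c1ccccc1)c1ccc(OC(C)C)cc1O
F8 | step 5 | 1-(2-hydroxy-4-isopropoxyphenyl)-2-(triphenyl-λ5-phosphanylidene)ethanone | O=C(C=P(c1ccccc1)(c1ccccc1)c1ccccc1)c1ccc(OC(C)C)cc1O
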